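**Strategy.** Numbering: lactone O1, C2(=O), C3=C4, C5, C6; side chain C1'–C10' from C6. The route rests on reading the dihydropyranone ring O1–C2–C3=C4–C5–C6 as a C2–C5 butadiene joined to a C6=O1 carbonyl, with the Z-alkene C1'=C2' carried as an alkyne so that C6 becomes the aldehyde carbon of an ynal. A single chromium-catalysed enantioselective hetero-Diels–Alder reaction of that ynal with (E)-1-methoxybuta-1,3-diene forms C5–C6 and O1–C2, closes the ring and sets C6. The ynal already holds the whole C1'–C10' chain: the syn C4'/C6' diol as an acetonide, O8' as a TBS ether, and all three carbinol centres fixed.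

Key step: step 11

**Remarks on the chemistry (assumptions and design choices)**
- Configuration audit: the target is (6S)-6-[(1Z,4R,6S,8R)-4,6,8-trihydroxy-10-phenyldec-1-enyl]-5,6-dihydro-2H-pyran-2-one, with C4'/C6' syn and C6'/C8' anti. Ynal 20 and adduct 22 carry exactly this geometry. In 22 the acetal is 2,6-cis, i.e. (2R,6S). CIP labels at C6' and elsewhere change with the protecting groups; the geometry does not.
- Assumption 1: B-allyldiisopinocampheylborane made from (+)-α-pinene (dIpc2B(allyl)) adds to the Si face of unbranched aldehydes, and its antipode to the Re face.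
- Assumption 2: the chromium Schiff-base catalyst shows the same sense of induction with an ynal as with other aldehydes. On that basis the (1S,2R)-aminoindanol ligand is chosen for 6S; should the first batch show the opposite sense, the (1R,2S) ligand is used.
- Design choice 1: C4' is set from the C6' carbinol by a substrate-controlled iodocarbonate cyclisation and epoxide opening. O6' therefore never needs a temporary protecting group, and no β-hydroxy aldehyde or reagent-controlled propargylation is required.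
- Design choice 2: the lactone is oxidised before the triol is unmasked, so the oxidant meets a single hydroxyl group.
- Handling: 22 and 23 are acid-labile acetals and should be chromatographed on Et3N-deactivated silica.

**Route**

Step 1
Reactants: 1 3-phenylpropanal; 2 B-allyldiisopinocampheylborane from (+)-α-pinene (dIpc2B(allyl))
Product: 4 (R)-1-phenylhex-5-en-3-ol, via diisopinocampheylborinate ester 3 (not isolated)
Conditions: 2 (1 M in pentane), Et2O, −78 °C; then NaOH (3 M aq.), H2O2 (30 %), 0 °C to rt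
Reagents that add atoms: none
Why: Brown asymmetric allylboration through a closed chair transition state in which the isopinocampheyl groups direct allyl transfer to the Si face of the aldehyde, setting C8' as R; alkaline peroxide then cleaves borinate 3.

Step 2
Reactants: 4 (R)-1-phenylhex-5-en-3-ol
Product: 5 (R)-tert-butyldimethyl[(1-phenylhex-5-en-3-yl)oxy]silane
Conditions: TBSCl, imidazole, DMF, rt
Reagents that add atoms: tert-butyldimethylsilyl chloride, CC(C)(C)[Si](C)(C)Cl
Why: Standard imidazole-mediated silylation of a secondary alcohol; the ether should carry O8' through all basic and oxidative steps and fall in the final acid step.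

Step 3
Reactants: 5 (R)-tert-butyldimethyl[(1-phenylhex-5-en-3-yl)oxy]silane
Product: 7 (R)-3-[(tert-butyldimethylsilyl)oxy]-5-phenylpentanal, via ozonide 6 (not isolated)
Conditions: O3, CH2Cl2, −78 °C (to first blue colour); then PPh3, −78 °C to rt
Reagents that add atoms: ozone, [O-][O+]=O
Why: Ozonolysis of the terminal alkene with reductive work-up (cycloaddition and recombination to ozonide 6, reduced by PPh3) should give the β-silyloxy aldehyde without touching C8' or the much less reactive phenyl ring.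

Step 4
Reactants: 7 (R)-3-[(tert-butyldimethylsilyl)oxy]-5-phenylpentanal; 8 B-allyldiisopinocampheylborane from (−)-α-pinene (lIpc2B(allyl))
Product: 10 (4R,6R)-6-[(tert-butyldimethylsilyl)oxy]-8-phenyloct-1-en-4-ol, via diisopinocampheylborinate ester 9 (not isolated)
Conditions: 8 (1 M in pentane), Et2O, −78 °C; then NaOH (3 M aq.), H2O2 (30 %), 0 °C to rt
Reagents that add atoms: none
Why: Brown allylboration with the antipodal reagent adds allyl to the Re face under reagent control (a β-silyloxy group gives little intrinsic bias in closed allylboration transition states), setting C6' anti to C8'.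

Step 5
Reactants: 10 (4R,6R)-6-[(tert-butyldimethylsilyl)oxy]-8-phenyloct-1-en-4-ol
Product: 11 tert-butyl (4R,6R)-6-[(tert-butyldimethylsilyl)oxy]-8-phenyloct-1-en-4-yl carbonate
Conditions: Boc2O, DMAP, MeCN, rt
Reagents that add atoms: di-tert-butyl dicarbonate, CC(C)(C)OC(=O)OC(=O)OC(C)(C)C
Why: DMAP-catalysed acylation of the secondary alcohol installs the carbonate that acts as the internal oxygen nucleophile in the next step.

Step 6
Reactants: 11 tert-butyl (4R,6R)-6-[(tert-butyldimethylsilyl)oxy]-8-phenyloct-1-en-4-yl carbonate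
Product: 12 (4S,6R)-6-{(2R)-2-[(tert-butyldimethylsilyl)oxy]-4-phenylbutyl}-4-(iodomethyl)-1,3-dioxan-2-one
Conditions: IBr, PhMe, −85 °C; aq. Na2S2O3/NaHCO3 quench
Reagents that add atoms: iodine monobromide, BrI
Why: Bartlett–Smith iodocarbonate cyclisation: IBr activates the terminal alkene and the carbonate carbonyl oxygen attacks 6-exo through a chair-like transition state with both ring substituents equatorial, so the new C4'–O bond forms cis to the C6' substituent (4',6'-syn) while tert-butyl leaves as its bromide.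

Step 7
Reactants: 12 (4S,6R)-6-{(2R)-2-[(tert-butyldimethylsilyl)oxy]-4-phenylbutyl}-4-(iodomethyl)-1,3-dioxan-2-one
Product: 13 (2R,4R)-4-[(tert-butyldimethylsilyl)oxy]-1-[(2S)-oxiran-2-yl]-6-phenylhexan-2-ol
Conditions: K2CO3, MeOH, rt
Reagents that add atoms: none
Why: Methanolysis of the cyclic carbonate frees the C4' alkoxide, which displaces the neighbouring primary iodide in a Williamson-type 3-exo closure to the terminal epoxide; no bond to C4' or C6' is broken, so both centres are retained.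

Step 8
Reactants: 13 (2R,4R)-4-[(tert-butyldimethylsilyl)oxy]-1-[(2S)-oxiran-2-yl]-6-phenylhexan-2-ol; 14 lithium acetylide–ethylenediamine complex (LiC≡CH·H2NCH2CH2NH2)
Product: 15 (4R,6R,8R)-8-[(tert-butyldimethylsilyl)oxy]-10-phenyldec-1-yne-4,6-diol
Conditions: 14 (4 equiv), DMSO/THF, 0 °C to rt; then H2O
Reagents that add atoms: none
Why: SN2 opening of the terminal epoxide at its CH2 carbon (C3') by the acetylide installs C2' and C1' as a terminal alkyne and leaves C4' untouched; excess reagent covers the free hydroxyl.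

Step 9
Reactants: 15 (4R,6R,8R)-8-[(tert-butyldimethylsilyl)oxy]-10-phenyldec-1-yne-4,6-diol
Product: 16 tert-butyl{[(2R)-1-[(4R,6R)-2,2-dimethyl-6-(prop-2-yn-1-yl)-1,3-dioxan-4-yl]-4-phenylbutan-2-yl]oxy}dimethylsilane
Conditions: 2,2-dimethoxypropane, PPTS (cat.), CH2Cl2, rt
Reagents that add atoms: 2,2-dimethoxypropane, COC(C)(C)OC
Why: Acid-catalysed transacetalisation of the syn 1,3-diol gives the chair 1,3-dioxane with both substituents equatorial, leaving silyl ether and alkyne untouched.

Step 10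
Reactants: 16 tert-butyl{[(2R)-1-[(4R,6R)-2,2-dimethyl-6-(prop-2-yn-1-yl)-1,3-dioxan-4-yl]-4-phenylbutan-2-yl]oxy}dimethylsilane; 17 N,N-dimethylformamide
Product: 20 4-[(4R,6R)-6-{(2R)-2-[(tert-butyldimethylsilyl)oxy]-4-phenylbutyl}-2,2-dimethyl-1,3-dioxan-4-yl]but-2-ynal, via lithium acetylide 18 (not isolated), via lithium hemiaminal alkoxide 19 (not isolated)
Conditions: n-BuLi, THF, −78 °C; DMF, −78 to 0 °C; reverse quench into aq. KH2PO4/MTBE, 0 °C
Reagents that add atoms: none
Why: Formylation of the lithium acetylide with DMF gives the tetrahedral adduct 19, and the reverse quench into phosphate buffer releases the ynal while keeping the liberated dimethylamine protonated, which should prevent conjugate addition and base-induced β-elimination of the C4' oxygen.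

Step 11
Reactants: 20 4-[(4R,6R)-6-{(2R)-2-[(tert-butyldimethylsilyl)oxy]-4-phenylbutyl}-2,2-dimethyl-1,3-dioxan-4-yl]but-2-ynal; 21 (E)-1-methoxybuta-1,3-diene
Product: 22 (2R,6S)-6-{3-[(4R,6R)-6-{(2R)-2-[(tert-butyldimethylsilyl)oxy]-4-phenylbutyl}-2,2-dimethyl-1,3-dioxan-4-yl]prop-1-yn-1-yl}-2-methoxy-5,6-dihydro-2H-pyran (2,6-cis)
Conditions: CrCl(L) (5 mol %; L = dianion of the Schiff base of 3-(1-adamantyl)-5-methylsalicylaldehyde and (1S,2R)-cis-1-amino-2-indanol; trivalent chromium), powdered 4 Å MS, 21 (3 equiv), minimum TBME, rt, 24–48 h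
Reagents that add atoms: none
Why: The chromium centre binds the aldehyde oxygen of 20 and the electron-rich diene adds in a concerted but asynchronous endo [4+2] cycloaddition, its terminal CH2 bonding to C6 and its methoxy-bearing carbon to O1. The closest known reaction type is the chromium Schiff-base-catalysed hetero-Diels–Alder reaction of 1-methoxybutadiene with aldehydes, ynals included. The dihydropyran ring is closed by the cycloaddition itself, suprafacial on diene and carbonyl, forming C5–C6 and O1–C2 in one event. C6 is set by the catalyst (the (1S,2R) ligand shields one face of the bound C=O and should give 6S), and the acetal carbon C2 follows from the endo transition state as the 2,6-cis isomer, a centre erased in step 13. The step needs facial selectivity at C6, head-to-tail regiochemistry and reaction at C=O in preference to the C≡C bond; the first is secured by the linear C1'≡C2' spacer, which keeps C4' four atoms from C6 and offers a slim rod to the catalyst pocket, the second by the polarisation of the methoxydiene, the third by Lewis-acid activation at oxygen.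

Step 12
Reactants: 22 (2R,6S)-6-{3-[(4R,6R)-6-{(2R)-2-[(tert-butyldimethylsilyl)oxy]-4-phenylbutyl}-2,2-dimethyl-1,3-dioxan-4-yl]prop-1-yn-1-yl}-2-methoxy-5,6-dihydro-2H-pyran
Product: 23 (2R,6S)-6-{(1Z)-3-[(4R,6R)-6-{(2R)-2-[(tert-butyldimethylsilyl)oxy]-4-phenylbutyl}-2,2-dimethyl-1,3-dioxan-4-yl]prop-1-en-1-yl}-2-methoxy-5,6-dihydro-2H-pyran
Conditions: H2 (1 atm), Lindlar catalyst (Pd/CaCO3 poisoned with Pb(OAc)2), quinoline, EtOAc, rt, stopped at one equivalent of H2
Reagents that add atoms: none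
Why: Lindlar semihydrogenation delivers H2 syn to the alkyne on the poisoned palladium surface, giving the Z-alkene C1'=C2', while the disubstituted ring alkene, both acetals and the silyl ether should be left alone.

Step 13
Reactants: 23 (2R,6S)-6-{(1Z)-3-[(4R,6R)-6-{(2R)-2-[(tert-butyldimethylsilyl)oxy]-4-phenylbutyl}-2,2-dimethyl-1,3-dioxan-4-yl]prop-1-en-1-yl}-2-methoxy-5,6-dihydro-2H-pyran
Product: 25 (6S)-6-{(1Z)-3-[(4R,6R)-6-{(2R)-2-[(tert-butyldimethylsilyl)oxy]-4-phenylbutyl}-2,2-dimethyl-1,3-dioxan-4-yl]prop-1-en-1-yl}-5,6-dihydro-2H-pyran-2-one, via lactol 24 (not isolated)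
Conditions: PPTS (cat.), acetone/H2O (10:1), rt; extractive work-up, crude lactol; then MnO2 (excess), CH2Cl2, rt
Reagents that add atoms: water, O
Why: PPTS in wet acetone hydrolyses the allylic methyl acetal through its allyl-stabilised oxocarbenium ion while the acetonide is held in place by the acetone solvent and the TBS ether is inert; MnO2 then oxidises the allylic lactol 24 to the unsaturated lactone (allylic alcohol oxidation), erasing the C2 acetal centre.

Step 14
Reactants: 25 (6S)-6-{(1Z)-3-[(4R,6R)-6-{(2R)-2-[(tert-butyldimethylsilyl)oxy]-4-phenylbutyl}-2,2-dimethyl-1,3-dioxan-4-yl]prop-1-en-1-yl}-5,6-dihydro-2H-pyran-2-one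
Product: 26 (6S)-6-[(1Z,4R,6S,8R)-4,6,8-trihydroxy-10-phenyldec-1-en-1-yl]-5,6-dihydro-2H-pyran-2-one
Conditions: HF (48 % aq.), MeCN, 0 °C to rt
Reagents that add atoms: none
Why: Aqueous HF hydrolyses the acetonide and cleaves the secondary TBS ether in one acidic operation; no base is present, so oxa-Michael addition, β-elimination and Z/E isomerisation of the lactone are not expected.

**Compound list**

1 | 3-phenylpropanal | O=CCCc1ccccc1 | starting material
2 | B-allyldiisopinocampheylborane from (+)-α-pinene (dIpc2B(allyl)) | C=CCB([C@@H]1C[C@@H]2C[C@H]([C@H]1C)C2(C)C)[C@@H]1C[C@@H]2C[C@H]([C@H]1C)C2(C)C | starting material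
3 | (R)-1-phenylhex-5-en-3-yl diisopinocampheylborinate | C=CC[C@H](OB([C@@H]1C[C@@H]2C[C@H]([C@H]1C)C2(C)C)[C@@H]1C[C@@H]2C[C@H]([C@H]1C)C2(C)C)CCc1ccccc1 | intermediate
4 | (R)-1-phenylhex-5-en-3-ol | C=CC[C@H](O)CCc1ccccc1 | intermediate
5 | (R)-tert-butyldimethyl[(1-phenylhex-5-en-3-yl)oxy]silane | C=CC[C@H](O[Si](C)(C)C(C)(C)C)CCc1ccccc1 | intermediate
6 | 3-{(2R)-2-[(tert-butyldimethylsilyl)oxy]-4-phenylbutyl}-1,2,4-trioxolane (ozonide, epimers at the ring carbon) | C1OC(C[C@H](O[Si](C)(C)C(C)(C)C)CCc2ccccc2)OO1 | intermediate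
7 | (R)-3-[(tert-butyldimethylsilyl)oxy]-5-phenylpentanal | O=CC[C@H](O[Si](C)(C)C(C)(C)C)CCc1ccccc1 | intermediate
8 | B-allyldiisopinocampheylborane from (−)-α-pinene (lIpc2B(allyl)) | C=CCB([C@H]1C[C@H]2C[C@@H]([C@@H]1C)C2(C)C)[C@H]1C[C@H]2C[C@@H]([C@@H]1C)C2(C)C | starting material
9 | (4R,6R)-6-[(tert-butyldimethylsilyl)oxy]-8-phenyloct-1-en-4-yl diisopinocampheylborinate | C=CC[C@@H](OB([C@H]1C[C@H]2C[C@@H]([C@@H]1C)C2(C)C)[C@H]1C[C@H]2C[C@@H]([C@@H]1C)C2(C)C)C[C@H](O[Si](C)(C)C(C)(C)C)CCc1ccccc1 | intermediate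
10 | (4R,6R)-6-[(tert-butyldimethylsilyl)oxy]-8-phenyloct-1-en-4-ol | C=CC[C@@H](O)C[C@H](O[Si](C)(C)C(C)(C)C)CCc1ccccc1 | intermediate
11 | tert-butyl (4R,6R)-6-[(tert-butyldimethylsilyl)oxy]-8-phenyloct-1-en-4-yl carbonate | C=CC[C@@H](OC(=O)OC(C)(C)C)C[C@H](O[Si](C)(C)C(C)(C)C)CCc1ccccc1 | intermediate
12 | (4S,6R)-6-{(2R)-2-[(tert-butyldimethylsilyl)oxy]-4-phenylbutyl}-4-(iodomethyl)-1,3-dioxan-2-one | IC[C@@H]1C[C@H](C[C@H](O[Si](C)(C)C(C)(C)C)CCc2ccccc2)OC(=O)O1 | intermediate
13 | (2R,4R)-4-[(tert-butyldimethylsilyl)oxy]-1-[(2S)-oxiran-2-yl]-6-phenylhexan-2-ol | C1O[C@H]1C[C@@H](O)C[C@H](O[Si](C)(C)C(C)(C)C)CCc2ccccc2 | intermediate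
14 | lithium acetylide–ethylenediamine complex | [Li+].[C-]#C.NCCN | starting material
15 | (4R,6R,8R)-8-[(tert-butyldimethylsilyl)oxy]-10-phenyldec-1-yne-4,6-diol | C#CC[C@@H](O)C[C@@H](O)C[C@H](O[Si](C)(C)C(C)(C)C)CCc1ccccc1 | intermediate
16 | tert-butyl{[(2R)-1-[(4R,6R)-2,2-dimethyl-6-(prop-2-yn-1-yl)-1,3-dioxan-4-yl]-4-phenylbutan-2-yl]oxy}dimethylsilane | C#CC[C@@H]1C[C@H](C[C@H](O[Si](C)(C)C(C)(C)C)CCc2ccccc2)OC(C)(C)O1 | intermediate
17 | N,N-dimethylformamide | CN(C)C=O | starting material
18 | lithium acetylide of 16 | [Li]C#CC[C@@H]1C[C@H](C[C@H](O[Si](C)(C)C(C)(C)C)CCc2ccccc2)OC(C)(C)O1 | intermediate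
19 | lithium 1-(dimethylamino)alk-2-yn-1-olate adduct of 18 and DMF (epimers at the new carbon) | [Li]OC(N(C)C)C#CC[C@@H]1C[C@H](C[C@H](O[Si](C)(C)C(C)(C)C)CCc2ccccc2)OC(C)(C)O1 | intermediate
20 | 4-[(4R,6R)-6-{(2R)-2-[(tert-butyldimethylsilyl)oxy]-4-phenylbutyl}-2,2-dimethyl-1,3-dioxan-4-yl]but-2-ynal | O=CC#CC[C@@H]1C[C@H](C[C@H](O[Si](C)(C)C(C)(C)C)CCc2ccccc2)OC(C)(C)O1 | intermediate
21 | (E)-1-methoxybuta-1,3-diene | CO/C=C/C=C | starting material
22 | (2R,6S)-6-{3-[(4R,6R)-6-{(2R)-2-[(tert-butyldimethylsilyl)oxy]-4-phenylbutyl}-2,2-dimethyl-1,3-dioxan-4-yl]prop-1-yn-1-yl}-2-methoxy-5,6-dihydro-2H-pyran (2,6-cis) | CO[C@H]1C=CC[C@@H](C#CC[C@@H]2C[C@H](C[C@H](O[Si](C)(C)C(C)(C)C)CCc3ccccc3)OC(C)(C)O2)O1 | intermediate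
23 | (2R,6S)-6-{(1Z)-3-[(4R,6R)-6-{(2R)-2-[(tert-butyldimethylsilyl)oxy]-4-phenylbutyl}-2,2-dimethyl-1,3-dioxan-4-yl]prop-1-en-1-yl}-2-methoxy-5,6-dihydro-2H-pyran | CO[C@H]1C=CC[C@@H](/C=C\C[C@@H]2C[C@H](C[C@H](O[Si](C)(C)C(C)(C)C)CCc3ccccc3)OC(C)(C)O2)O1 | intermediate
24 | (6S)-6-{(1Z)-3-[(4R,6R)-6-{(2R)-2-[(tert-butyldimethylsilyl)oxy]-4-phenylbutyl}-2,2-dimethyl-1,3-dioxan-4-yl]prop-1-en-1-yl}-5,6-dihydro-2H-pyran-2-ol (anomers) | OC1C=CC[C@@H](/C=C\C[C@@H]2C[C@H](C[C@H](O[Si](C)(C)C(C)(C)C)CCc3ccccc3)OC(C)(C)O2)O1 | intermediate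
25 | (6S)-6-{(1Z)-3-[(4R,6R)-6-{(2R)-2-[(tert-butyldimethylsilyl)oxy]-4-phenylbutyl}-2,2-dimethyl-1,3-dioxan-4-yl]prop-1-en-1-yl}-5,6-dihydro-2H-pyran-2-one | O=C1C=CC[C@@H](/C=C\C[C@@H]2C[C@H](C[C@H](O[Si](C)(C)C(C)(C)C)CCc3ccccc3)OC(C)(C)O2)O1 | intermediate
26 | (6S)-6-[(1Z,4R,6S,8R)-4,6,8-trihydroxy-10-phenyldec-1-en-1-yl]-5,6-dihydro-2H-pyran-2-one | O=C1C=CC[C@@H](/C=C\C[C@@H](O)C[C@@H](O)C[C@H](O)CCc2ccccc2)O1 | target

**Totals**
Total step count: 14. Longest linear sequence: 14 steps (from 1; all other inputs are commercial).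

**Steps most likely to fail, with fallbacks**

1. Step 11. What may go wrong: insufficient facial discrimination by the catalyst on this large ynal (a mismatched pairing with the distant chain centres cannot be excluded), competing carbocyclic Diels–Alder addition of the diene across the activated C≡C bond, or slow turnover. Fallback, setting out from 20 and coming back at 25: C6 is set instead by a Brown allylboration of 20 with 2 at −78 °C (Si-face addition), which gives the diisopinocampheylborinate ester F1 and, after NaOH/H2O2, the (4S)-enynol F2. Lindlar semihydrogenation (H2, Pd/CaCO3 poisoned with Pb(OAc)2, quinoline) then gives the (4S,5Z)-dienol F3, and acryloyl chloride with Et3N and DMAP gives the acrylate F4. Ring-closing metathesis with the second-generation Grubbs catalyst RuCl2(=CHPh)(PCy3)(H2IMes) in CH2Cl2 at 40 °C, which initiates at the terminal allyl alkene and closes onto the acrylate, forms the six-membered lactone and returns to the route at 25.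

2. Step 13. What may go wrong: loss of the acetonide competing with hydrolysis of the methyl acetal, giving mixtures of partly deprotected lactols that oxidise unevenly. Fallback, setting out from 23 and coming back at 26: the protecting groups are given up at this stage. Aqueous HCl (1 M) in THF removes methyl acetal, acetonide and silyl ether together and gives the triol lactol F5. MnO2 in acetone/CH2Cl2 then oxidises only the allylic lactol, since the three secondary alcohols are unactivated, and leads directly to 26.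

3. Step 8. What may go wrong: migration of the silyl group from O8' to the neighbouring alkoxide, or incomplete opening, under the strongly basic conditions in DMSO. Fallback, setting out from 13 and coming back at 15: the epoxide is opened under Lewis-acid activation at low temperature with a capped alkyne. Lithium (trimethylsilyl)acetylide (from ethynyltrimethylsilane and n-BuLi) with BF3·OEt2 in THF at −78 °C gives the C-silylated diol F6, and K2CO3 in MeOH then removes the alkynyl silyl group to return to 15.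

**Further compounds**

F1 | step 11 | (4S)-7-[(4R,6R)-6-{(2R)-2-[(tert-butyldimethylsilyl)oxy]-4-phenylbutyl}-2,2-dimethyl-1,3-dioxan-4-yl]hept-1-en-5-yn-4-yl diisopinocampheylborinate | C=CC[C@H](OB([C@@H]1C[C@@H]2C[C@H]([C@H]1C)C2(C)C)[C@@H]1C[C@@H]2C[C@H]([C@H]1C)C2(C)C)C#CC[C@@H]1C[C@H](C[C@H](O[Si](C)(C)C(C)(C)C)CCc2ccccc2)OC(C)(C)O1
F2 | step 11 | (4S)-7-[(4R,6R)-6-{(2R)-2-[(tert-butyldimethylsilyl)oxy]-4-phenylbutyl}-2,2-dimethyl-1,3-dioxan-4-yl]hept-1-en-5-yn-4-ol | C=CC[C@H](O)C#CC[C@@H]1C[C@H](C[C@H](O[Si](C)(C)C(C)(C)C)CCc2ccccc2)OC(C)(C)O1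
F3 | step 11 | (4S,5Z)-7-[(4R,6R)-6-{(2R)-2-[(tert-butyldimethylsilyl)oxy]-4-phenylbutyl}-2,2-dimethyl-1,3-dioxan-4-yl]hepta-1,5-dien-4-ol | C=CC[C@H](O)/C=C\C[C@@H]1C[C@H](C[C@H](O[Si](C)(C)C(C)(C)C)CCc2ccccc2)OC(C)(C)O1
F4 | step 11 | (4S,5Z)-7-[(4R,6R)-6-{(2R)-2-[(tert-butyldimethylsilyl)oxy]-4-phenylbutyl}-2,2-dimethyl-1,3-dioxan-4-yl]hepta-1,5-dien-4-yl prop-2-enoate | C=CC[C@H](OC(=O)C=C)/C=C\C[C@@H]1C[C@H](C[C@H](O[Si](C)(C)C(C)(C)C)CCc2ccccc2)OC(C)(C)O1
F5 | step 13 | (6S)-6-[(1Z,4R,6S,8R)-4,6,8-trihydroxy-10-phenyldec-1-en-1-yl]-5,6-dihydro-2H-pyran-2-ol (anomers) | OC1C=CC[C@@H](/C=C\C[C@@H](O)C[C@@H](O)C[C@H](O)CCc2ccccc2)O1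
F6 | step 8 | (4R,6R,8R)-8-[(tert-butyldimethylsilyl)oxy]-10-phenyl-1-(trimethylsilyl)dec-1-yne-4,6-diol | C[Si](C)(C)C#CC[C@@H](O)C[C@@H](O)C[C@H](O[Si](C)(C)C(C)(C)C)CCc1ccccc1
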